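The bond between the benzylic CH2 (C7, on guaiacyl ring A) and the CHMe carbon (C8, on dienone ring B) is disconnected. C8 lies para to the ring-B carbonyl oxygen, so in a phenolic precursor it is the exocyclic carbon of a p-quinone methide. C7, benzylic to ring A, is made nucleophilic by a traceless carboxyl group (homovanillic acid). The key step unites a racemic ring-B p-hydroxybenzylic alcohol with the bis-silyl ketene acetal of the ring-A acid under chiral Brønsted acid catalysis, forming C7–C8 and the C8 stereocentre enantioconvergently. Decarboxylation, then iodine(III) dearomatisation of ring B in methanol, installs the quaternary C4 methyl ether.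

Key step: step 6

Assumption: for each chiral reagent (IDPi acid in step 6, aryl-λ3-iodane in step 8) the antipode that gives the configuration shown is to be identified by a trial with both antipodes; one antipode of the IDPi acid is written for definiteness.

Step 1
Reactants: 1 1-(4-hydroxy-2-methoxyphenyl)ethan-1-one; 2 allyl bromide
Product: 3 1-[2-methoxy-4-(prop-2-en-1-yloxy)phenyl]ethan-1-one
Conditions: K2CO3, acetone, reflux
Reagents that add atoms: none
Why: Williamson ether synthesis; the only acidic OH is the phenol, whose phenoxide is O-alkylated by the allylic bromide.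

Step 2
Reactants: 3 1-[2-methoxy-4-(prop-2-en-1-yloxy)phenyl]ethan-1-one
Product: 4 1-[4-hydroxy-2-methoxy-5-(prop-2-en-1-yl)phenyl]ethan-1-one
Conditions: PhNEt2, 195 °C (sealed tube)
Reagents that add atoms: none
Why: Aromatic Claisen rearrangement ([3,3] shift, then tautomerisation); migration should favour C5 over C3 because C3 is flanked by the methoxy group and a meta donor directs the allyl group to the position para to itself; the minor C3 isomer is removed by chromatography.

Step 3
Reactants: 4 1-[4-hydroxy-2-methoxy-5-(prop-2-en-1-yl)phenyl]ethan-1-one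
Product: 5 rac-1-[4-hydroxy-2-methoxy-5-(prop-2-en-1-yl)phenyl]ethan-1-ol
Conditions: NaBH4, MeOH, 0 °C to rt; sat. NH4Cl work-up
Reagents that add atoms: none
Why: Hydride reduction of the aryl ketone; the racemic carbinol suffices because step 6 is enantioconvergent, and a neutral work-up protects this ionisable p-hydroxybenzylic alcohol.

Step 4
Reactants: 6 (4-hydroxy-3-methoxyphenyl)acetic acid (homovanillic acid)
Product: 8 {3-methoxy-4-[(triisopropylsilyl)oxy]phenyl}acetic acid, via bis-silyl intermediate 7 (not isolated)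
Conditions: TIPSCl (2.2 equiv), imidazole, DMF, rt; then 1 M HCl–THF, rt
Reagents that add atoms: chlorotriisopropylsilane, CC(C)[Si](Cl)(C(C)C)C(C)C
Why: Silylation of both OH groups followed by selective hydrolysis of the labile silyl ester leaves the robust aryl TIPS ether, which keeps ring A inert to iodine(III) in step 8.

Step 5
Reactants: 8 {3-methoxy-4-[(triisopropylsilyl)oxy]phenyl}acetic acid
Product: 9 2-{3-methoxy-4-[(triisopropylsilyl)oxy]phenyl}-1,1-bis[(trimethylsilyl)oxy]ethene
Conditions: LDA (2.2 equiv), THF, −78 °C; TMSCl (2.5 equiv), −78 °C to rt; filtration under Ar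
Reagents that add atoms: chlorotrimethylsilane, C[Si](C)(C)Cl
Why: Double deprotonation of the arylacetic acid and O-silylation of the enediolate (silyl ketene acetal formation) give a neutral carboxylic acid enolate equivalent.

Step 6
Reactants: 5 rac-1-[4-hydroxy-2-methoxy-5-(prop-2-en-1-yl)phenyl]ethan-1-ol; 9 2-{3-methoxy-4-[(triisopropylsilyl)oxy]phenyl}-1,1-bis[(trimethylsilyl)oxy]ethene
Product: 12 (3R)-3-[4-hydroxy-2-methoxy-5-(prop-2-en-1-yl)phenyl]-2-{3-methoxy-4-[(triisopropylsilyl)oxy]phenyl}butanoic acid (C2 epimers), via quinone methide 10 (not isolated), via persilylated adduct 11 (not isolated)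
Conditions: 9 (3 equiv), (S,S)-IDPi chiral Brønsted acid (3 mol %), 5 Å MS, toluene, −60 to −40 °C; then 1 M HCl–THF
Reagents that add atoms: none
Why: Proposed new method: the chiral acid ionises racemic 5 (dehydration, aided by O-silylation by 9) to the E-configured p-quinone methide 10, held as its O-protonated or O-silylated benzylic cation inside the confined chiral anion, and the nucleophilic carbon of ketene acetal 9 adds to the exocyclic carbon (1,6-addition), which rearomatises ring B; silyl transfer releases the catalyst and work-up hydrolyses 11 to 12. The closest known reaction types are chiral-phosphoric-acid-catalysed enantioconvergent substitutions of racemic p-hydroxybenzylic alcohols through p-quinone methides, Lewis-acid Mukaiyama–Michael 1,6-additions of silyl ketene acetals to p-quinone methides, and chiral-counteranion-directed additions of silyl ketene acetals to cationic electrophiles. No ring is closed. The new C3 centre (R; C8 of the target) is set by the chiral counteranion, which shields one face of the planar cation so that both enantiomers of 5 converge; the C2 centre is not controlled and is of no consequence because it becomes CH2 in step 7. The step needs C-alkylation at the exocyclic carbon in preference to proton loss to the vinylphenol or Friedel–Crafts attack on the electron-rich rings; low temperature, excess 9 and the single cation geometry enforced by A(1,3) strain between the methyl group and the ring methoxy group should secure this.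

Step 7
Reactants: 12 (3R)-3-[4-hydroxy-2-methoxy-5-(prop-2-en-1-yl)phenyl]-2-{3-methoxy-4-[(triisopropylsilyl)oxy]phenyl}butanoic acid
Product: 14 5-methoxy-4-[(2R)-1-{3-methoxy-4-[(triisopropylsilyl)oxy]phenyl}propan-2-yl]-2-(prop-2-en-1-yl)phenol, via phthalimidoyl ester 13 (not isolated)
Conditions: N-hydroxyphthalimide, DIC, CH2Cl2, rt; then Hantzsch ester, Ru(bpy)3(PF6)2 (1 mol %), blue LEDs, rt
Reagents that add atoms: none
Why: Reductive radical decarboxylation of a redox-active N-acyloxyphthalimide: single-electron reduction of 13 releases CO2 and a C7 benzylic radical that takes a hydrogen atom from the Hantzsch ester; the C8 centre is untouched, and the step is placed before dearomatisation because a C7 radical next to a dienone ring would fragment.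

Step 8
Reactants: 14 5-methoxy-4-[(2R)-1-{3-methoxy-4-[(triisopropylsilyl)oxy]phenyl}propan-2-yl]-2-(prop-2-en-1-yl)phenol
Product: 15 (4S)-4,5-dimethoxy-4-[(2R)-1-{3-methoxy-4-[(triisopropylsilyl)oxy]phenyl}propan-2-yl]-2-(prop-2-en-1-yl)cyclohexa-2,5-dien-1-one
Conditions: preformed lactamide-based chiral aryl-λ3-iodane diacetate (1.1 equiv; antipode chosen for the 4S configuration), MeOH–CH2Cl2, −40 °C
Reagents that add atoms: methanol, CO
Why: Iodine(III)-mediated oxidative dearomatisation of a 4-alkylphenol: methanol attacks the alkyl-bearing para carbon of the phenol-bound iodane to give the cross-conjugated p-quinol methyl ether; the C4 configuration is to be set by the C2-symmetric chiral iodane, since the C8 centre biases the faces only weakly, and the C4 epimer is a separable diastereomer.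

Step 9
Reactants: 15 (4S)-4,5-dimethoxy-4-[(2R)-1-{3-methoxy-4-[(triisopropylsilyl)oxy]phenyl}propan-2-yl]-2-(prop-2-en-1-yl)cyclohexa-2,5-dien-1-one
Product: 16 (4S)-4-[(2R)-1-(4-hydroxy-3-methoxyphenyl)propan-2-yl]-4,5-dimethoxy-2-(prop-2-en-1-yl)cyclohexa-2,5-dien-1-one
Conditions: TBAF, AcOH, THF, 0 °C
Reagents that add atoms: none
Why: Buffered fluoride desilylation unmasks the ring-A phenol without touching the vinylogous ester, the tertiary methyl ether, the allyl group or either stereocentre.

Compound list
1 | 1-(4-hydroxy-2-methoxyphenyl)ethan-1-one | CC(=O)c1ccc(O)cc1OC | starting material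
2 | allyl bromide (3-bromoprop-1-ene) | C=CCBr | starting material
3 | 1-[2-methoxy-4-(prop-2-en-1-yloxy)phenyl]ethan-1-one | CC(=O)c1ccc(OCC=C)cc1OC | intermediate
4 | 1-[4-hydroxy-2-methoxy-5-(prop-2-en-1-yl)phenyl]ethan-1-one | CC(=O)c1cc(CC=C)c(O)cc1OC | intermediate
5 | rac-1-[4-hydroxy-2-methoxy-5-(prop-2-en-1-yl)phenyl]ethan-1-ol | CC(O)c1cc(CC=C)c(O)cc1OC | intermediate
6 | (4-hydroxy-3-methoxyphenyl)acetic acid (homovanillic acid) | OC(=O)Cc1ccc(O)c(OC)c1 | starting material
7 | triisopropylsilyl {3-methoxy-4-[(triisopropylsilyl)oxy]phenyl}acetate (not isolated) | CC(C)[Si](OC(=O)Cc1ccc(O[Si](C(C)C)(C(C)C)C(C)C)c(OC)c1)(C(C)C)C(C)C | intermediate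
8 | {3-methoxy-4-[(triisopropylsilyl)oxy]phenyl}acetic acid | OC(=O)Cc1ccc(O[Si](C(C)C)(C(C)C)C(C)C)c(OC)c1 | intermediate
9 | 2-{3-methoxy-4-[(triisopropylsilyl)oxy]phenyl}-1,1-bis[(trimethylsilyl)oxy]ethene | C[Si](C)(C)OC(O[Si](C)(C)C)=Cc1ccc(O[Si](C(C)C)(C(C)C)C(C)C)c(OC)c1 | intermediate
10 | (4E)-4-ethylidene-5-methoxy-2-(prop-2-en-1-yl)cyclohexa-2,5-dien-1-one (p-quinone methide, not isolated) | C/C=C1\C=C(CC=C)C(=O)C=C1OC | intermediate
11 | trimethylsilyl (3R)-3-{2-methoxy-5-(prop-2-en-1-yl)-4-[(trimethylsilyl)oxy]phenyl}-2-{3-methoxy-4-[(triisopropylsilyl)oxy]phenyl}butanoate (C2 epimers, not isolated) | C=CCc1cc([C@H](C)C(C(=O)O[Si](C)(C)C)c2ccc(O[Si](C(C)C)(C(C)C)C(C)C)c(OC)c2)c(OC)cc1O[Si](C)(C)C | intermediate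
12 | (3R)-3-[4-hydroxy-2-methoxy-5-(prop-2-en-1-yl)phenyl]-2-{3-methoxy-4-[(triisopropylsilyl)oxy]phenyl}butanoic acid (C2 epimers) | C=CCc1cc([C@H](C)C(C(=O)O)c2ccc(O[Si](C(C)C)(C(C)C)C(C)C)c(OC)c2)c(OC)cc1O | intermediate
13 | 1,3-dioxoisoindolin-2-yl (3R)-3-[4-hydroxy-2-methoxy-5-(prop-2-en-1-yl)phenyl]-2-{3-methoxy-4-[(triisopropylsilyl)oxy]phenyl}butanoate (not isolated) | O=C(ON1C(=O)c2ccccc2C1=O)C(c1ccc(O[Si](C(C)C)(C(C)C)C(C)C)c(OC)c1)[C@@H](C)c1cc(CC=C)c(O)cc1OC | intermediate
14 | 5-methoxy-4-[(2R)-1-{3-methoxy-4-[(triisopropylsilyl)oxy]phenyl}propan-2-yl]-2-(prop-2-en-1-yl)phenol | C=CCc1cc([C@H](C)Cc2ccc(O[Si](C(C)C)(C(C)C)C(C)C)c(OC)c2)c(OC)cc1O | intermediate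
15 | (4S)-4,5-dimethoxy-4-[(2R)-1-{3-methoxy-4-[(triisopropylsilyl)oxy]phenyl}propan-2-yl]-2-(prop-2-en-1-yl)cyclohexa-2,5-dien-1-one | C=CCC1=C[C@@](OC)([C@H](C)Cc2ccc(O[Si](C(C)C)(C(C)C)C(C)C)c(OC)c2)C(OC)=CC1=O | intermediate
16 | (4S)-4-[(2R)-1-(4-hydroxy-3-methoxyphenyl)propan-2-yl]-4,5-dimethoxy-2-(prop-2-en-1-yl)cyclohexa-2,5-dien-1-one | C=CCC1=C[C@@](OC)([C@H](C)Cc2ccc(O)c(OC)c2)C(OC)=CC1=O | target

Total step count: 9
Longest linear sequence: 7 steps (steps 1, 2, 3, 6, 7, 8, 9)

Steps most likely to fail

Step 6 (Proposed new method): the ion pair may discriminate the two faces of the cation poorly, or the cation may be lost through proton loss to the vinylphenol or Friedel–Crafts self-alkylation before the ketene acetal captures it. The fallback uses known chemistry, with auxiliary control and separation. It sets out from acid 8, whose mixed pivalic anhydride is N-acylated with lithiated (S)-4-benzyl-oxazolidin-2-one to give (4S)-4-benzyl-3-({3-methoxy-4-[(triisopropylsilyl)oxy]phenyl}acetyl)-1,3-oxazolidin-2-one F1. Its chlorotitanium enolate (TiCl4, i-Pr2NEt, CH2Cl2, −78 °C) is alkylated by alcohol 5, which the Lewis acid ionises in situ, to give the (2S,3R)-configured N-acyl oxazolidinone F2. The auxiliary fixes C2, so the C3 epimers are diastereomers and the (3R) one is taken by chromatography. LiOH/H2O2 then returns to the route at acid 12, as a single C2 epimer.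

Step 8: facial selection at the para carbon may be weak, because the chiral iodine centre sits far from C4 and the C8 centre gives little or even opposing bias; attack at the allyl-bearing ortho carbon may also compete. The fallback sets out from phenol 14, which is oxidised with PhI(OAc)2 in MeOH without chiral control. Dienone 15 is separated by chromatography from its C4 epimer, the (4R)-dienone F3. F3 is returned to 14 by Zn/AcOH reductive rearomatisation (loss of methanol) for another pass, and the route is rejoined at 15.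

Step 2: the allyl group may migrate to C3, between the two oxygen substituents, instead of C5 (poor regioselectivity). The fallback sets out from ketone 1. Electrophilic bromination (NBS, MeCN, 0 °C) at C5, ortho to the hydroxyl and para to the methoxy group, gives 1-(5-bromo-4-hydroxy-2-methoxyphenyl)ethan-1-one F4. Stille coupling with allyltributylstannane (Pd(PPh3)4, DMF, 90 °C) then installs the allyl group with fixed regiochemistry and rejoins the route at 4.

Further compounds
F1 | step 6 | (4S)-4-benzyl-3-({3-methoxy-4-[(triisopropylsilyl)oxy]phenyl}acetyl)-1,3-oxazolidin-2-one | O=C(Cc1ccc(O[Si](C(C)C)(C(C)C)C(C)C)c(OC)c1)N1[C@@H](Cc2ccccc2)COC1=O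
F2 | step 6 | (4S)-4-benzyl-3-[(2S,3R)-3-[4-hydroxy-2-methoxy-5-(prop-2-en-1-yl)phenyl]-2-{3-methoxy-4-[(triisopropylsilyl)oxy]phenyl}butanoyl]-1,3-oxazolidin-2-one | O=C([C@@H]([C@@H](C)c1cc(CC=C)c(O)cc1OC)c1ccc(O[Si](C(C)C)(C(C)C)C(C)C)c(OC)c1)N1[C@@H](Cc2ccccc2)COC1=O
F3 | step 8 | (4R)-4,5-dimethoxy-4-[(2R)-1-{3-methoxy-4-[(triisopropylsilyl)oxy]phenyl}propan-2-yl]-2-(prop-2-en-1-yl)cyclohexa-2,5-dien-1-one | C=CCC1=C[C@](OC)([C@H](C)Cc2ccc(O[Si](C(C)C)(C(C)C)C(C)C)c(OC)c2)C(OC)=CC1=O
F4 | step 2 | 1-(5-bromo-4-hydroxy-2-methoxyphenyl)ethan-1-one | CC(=O)c1cc(Br)c(O)cc1OC
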